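The cyclohexane ring (C1 CHOH, C2 CHOAng, C3 CMeOH, C4 CHCl, C5, C6 side-chain carbon) is cut across C1–C6 and C3–C4 into a C1–C3 ketone and a C4–C6 enal. The key step is an α,α′-annulation: enantioselective Mukaiyama–Michael addition (C1–C6), then in the same flask a chelate-controlled aldol (C3–C4). It exploits the 1,3-cis-diaxial oxygens on C1 and C3: in the precursor, the silyl enol ether of 2,2,4-trimethyl-1,3-dioxan-5-one, they are tied as an acetonide, so closure must give a 2,4-dioxabicyclo[3.3.1]nonan-9-one with C1, C3, C4, C6 set and C2 as bridging ketone. The acetonide is cleaved later; the aldol oxygen becomes chloride via the C3–C4 epoxide.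

Key step: step 5

Remarks on the chemistry
- Locants follow the target throughout: ring C1–C6 as above; side chain C7 (=C14H2), C8 (CH–OAng), C9 (CH2), C10–C11 (epoxide). α is the ring face that carries the oxygens on C1, C2, C3 and the side chain on C6; β is the face of Cl and the C3 methyl. Ang = angeloyl, (Z)-2-methylbut-2-enoyl. In these locants the target is 1S,2S,3S,4S,6R,8S,10R.
- Compounds 4, 5 and 6 are racemic; their only stereocentre (C3) is planarised again in step 5.
- Assumption: the D-fructose-derived ketone of step 14 gives the 10R epoxide, as expected from its spiro transition-state model for 2-methylalk-2-enes. The sense of induction of the chromium ligand in step 9 is set by choosing its enantiomer.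

Step 1
Reactants: 1 2,2-dimethyl-1,3-dioxan-5-one; 2 N,N-dimethylhydrazine
Product: 3 2,2-dimethyl-1,3-dioxan-5-one N,N-dimethylhydrazone
Conditions: 2 (1.5 equiv), cyclohexane, reflux, Dean–Stark trap
Reagents that add atoms: none
Why: Hydrazone formation turns the self-condensing dioxanone into a substrate that can be cleanly mono-C-alkylated through its azaenolate.

Step 2
Reactants: 3 2,2-dimethyl-1,3-dioxan-5-one N,N-dimethylhydrazone
Product: 5 2,2,4-trimethyl-1,3-dioxan-5-one (racemic), via methylated hydrazone 4 (not isolated)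
Conditions: LDA, THF, −78 °C; MeI, −78 °C → rt; then sat. aq. oxalic acid, Et2O, rt
Reagents that add atoms: iodomethane, CI; water, O
Why: Azaenolate alkylation (Corey–Enders type) installs the C3 methyl, and mild biphasic hydrolysis should return the ketone without touching the acetonide; the new centre is deliberately left racemic.

Step 3
Reactants: 5 2,2,4-trimethyl-1,3-dioxan-5-one
Product: 6 trimethyl[(2,2,4-trimethyl-4H-1,3-dioxin-5-yl)oxy]silane (racemic)
Conditions: LDA, Me3SiCl (in situ quench), THF, −78 °C
Reagents that add atoms: chlorotrimethylsilane, C[Si](C)(C)Cl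
Why: Kinetic deprotonation with internal silyl quench should take the less hindered CH2 (C1) and not the methyl-bearing C3, which fixes the nucleophilic carbon for the Michael step (regioselective silyl enol ether formation).

Step 4
Reactants: 7 3-(trimethylsilyl)prop-2-ynal; 8 (triphenylphosphoranylidene)acetaldehyde
Product: 9 (E)-5-(trimethylsilyl)pent-2-en-4-ynal
Conditions: toluene, rt
Reagents that add atoms: none
Why: Wittig olefination with the stabilised formyl ylide should give the (E)-enal; the silyl cap on the alkyne later blocks 1,6-addition.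

Step 5
Reactants: 6 trimethyl[(2,2,4-trimethyl-4H-1,3-dioxin-5-yl)oxy]silane; 9 (E)-5-(trimethylsilyl)pent-2-en-4-ynal
Product: 11 8-hydroxy-1,3,3-trimethyl-6-[(trimethylsilyl)ethynyl]-2,4-dioxabicyclo[3.3.1]nonan-9-one (target locants: O1/O3 acetonide on the α face, C2 ketone, 4β-OH axial and anti to O3, 6α-alkynyl equatorial), via keto aldehyde 10 (not isolated)
Conditions: (2R,5R)-5-benzyl-2-tert-butyl-3-methylimidazolidin-4-one·2,4-dinitrobenzoic acid (20 mol %), H2O (2 equiv), CH2Cl2, −40 °C; then MgBr2·OEt2 (4 equiv), i-Pr2NEt, −20 → 0 °C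
Reagents that add atoms: none
Why: The imidazolidinone condenses with 9 to an (E)-iminium ion that is attacked at C6 by enol ether carbon C1 of 6 (Mukaiyama–Michael addition; water takes up the silyl group and releases keto aldehyde 10 and the catalyst), and MgBr2/amine then soft-enolises the ketone toward C3 so that the magnesium enolate adds to aldehyde carbon C4 (intramolecular aldol). The closest known reaction types are the iminium-catalysed Mukaiyama–Michael addition of silyl enol ethers to enals and the Stork-type α,α′-annulation of cyclic ketones with enals to bicyclo[3.3.1]nonan-9-ones, here applied to a dioxanone. The carbocycle closes by a 6-(enolendo)-exo-trig aldol that is possible only when both new bonds are axial on the dioxanone, so O1 and O3 end 1,3-cis-diaxial on the new ring, held by the acetonide. C6 is set by the catalyst (its benzyl group covers the Si face of C6 in the iminium ion, so attack on the Re face gives 6R); C1 is epimerisable in 10 and should funnel into the isomer that cyclises with the alkynyl group equatorial; C3 is fixed by the bridge; the C4 hydroxyl should become axial (β) because magnesium holds enolate and aldehyde oxygens together in a chair transition state. The step needs 1,4- instead of 1,6- or 1,2-addition (secured by iminium activation and the silyl cap), attack through C1 and not C3 (secured by the regiodefined enol ether 6), and an aldol that stops at the ketol (C3 is quaternary and C1 a bridgehead, so no dehydration is possible).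

Step 6
Reactants: 11 bicyclic ketol
Product: 13 6-ethynyl-1,3,3-trimethyl-2,4-dioxabicyclo[3.3.1]nonane-8,9-diol (2α-OH, 4β-OH in target locants), via silyl diol 12 (not isolated)
Conditions: Me4NBH(OAc)3, MeCN–AcOH (1:1), −25 °C; aqueous work-up; crude product, K2CO3 (cat.), MeOH, rt
Reagents that add atoms: none
Why: Evans–Saksena reduction, in which the axial C4 hydroxyl binds the borohydride and delivers hydride intramolecularly to the β face of C2, should give the 2α-alcohol anti to the 4β-hydroxyl; methanolysis then removes the alkynyl silane.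

Step 7
Reactants: 13 alkynyl diol
Product: 14 6-(1-iodoethenyl)-1,3,3-trimethyl-2,4-dioxabicyclo[3.3.1]nonane-8,9-diol
Conditions: i-Bu2AlH (3.5 equiv), NiCl2(dppp) (3 mol %), THF, 0 → 22 °C; then N-iodosuccinimide, 0 °C
Reagents that add atoms: N-iodosuccinimide, O=C1CCC(=O)N1I
Why: Nickel-catalysed hydroalumination of a terminal alkyne is α-selective with the dppp ligand (aluminium on the internal carbon C7), and iodinolysis of the alkenylalane should give the 2-iodo-1-alkene under non-acidic conditions that spare the acetonide; the two hydroxyls are first converted to aluminium alkoxides by the excess hydride.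

Step 8
Reactants: 15 4-methylpent-3-en-1-ol
Product: 16 4-methylpent-3-enal
Conditions: Dess–Martin periodinane, CH2Cl2, 0 °C; used at once as a solution
Reagents that add atoms: none
Why: Dess–Martin oxidation under mild, non-basic conditions should give the β,γ-unsaturated aldehyde without migration of the double bond into conjugation.

Step 9
Reactants: 14 vinyl iodide; 16 4-methylpent-3-enal
Product: 17 6-[(3S)-3-hydroxy-6-methylhepta-1,5-dien-2-yl]-1,3,3-trimethyl-2,4-dioxabicyclo[3.3.1]nonane-8,9-diol (8S in target locants)
Conditions: CrCl2 (4 equiv), (R)-N-[2-(4-isopropyl-4,5-dihydrooxazol-2-yl)-6-methylphenyl]methanesulfonamide (4.4 equiv), Et3N, NiCl2 (2 mol %), THF, rt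
Reagents that add atoms: none
Why: Nozaki–Hiyama–Kishi coupling forms C7–C8 chemoselectively at the aldehyde in the presence of free hydroxyls, and the chiral sulfonamide ligand on chromium is to direct the alkenyl group to the Re face of the aldehyde (8S, reagent control; the antipodal ligand is used should the first run show the opposite sense).

Step 10
Reactants: 17 triol; 18 angelic acid
Product: 19 C2,C8-bis-angelate of 17 (4β-OH free)
Conditions: 18 (4 equiv), 2,4,6-trichlorobenzoyl chloride (4 equiv), Et3N, toluene, rt; then 17, 75 °C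
Reagents that add atoms: none
Why: Yamaguchi-type mixed-anhydride acylation without DMAP should transfer the angeloyl group without Z→E isomerisation to the allylic C8 and equatorial C2 hydroxyls, while the axial, neopentyl C4 hydroxyl (1,3-diaxial to H2 and H6, next to quaternary C3) is expected to stay free.

Step 11
Reactants: 19 bis-angelate
Product: 20 4β-methanesulfonate of 19
Conditions: MsCl, Et3N, CH2Cl2, 0 °C → rt
Reagents that add atoms: methanesulfonyl chloride, CS(=O)(=O)Cl
Why: Mesylation via sulfene should tolerate the hindered axial C4 alcohol, which is the only free hydroxyl.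

Step 12
Reactants: 20 acetonide mesylate
Product: 21 cyclohexane-1α,3α-diol with 2α-OAng, 3β-CH3, 4β-OMs and 6α-[(3S)-3-(angeloyloxy)-6-methylhepta-1,5-dien-2-yl]
Conditions: AcOH–H2O (4:1), 35 °C
Reagents that add atoms: none
Why: Acid hydrolysis of the strained 1,3-diaxial acetonide should free the C1 and C3 hydroxyls under conditions that leave mesylate, angelates and alkenes intact (acetal cleavage).

Step 13
Reactants: 21 diol mesylate
Product: 23 10,11-alkene analogue of the target (3α-OH, 4β-Cl), via ring epoxide 22 (not isolated)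
Conditions: Cs2CO3, MeCN, 0 °C → rt; then LiCl, AcOH, THF, rt
Reagents that add atoms: lithium chloride, [Li+].[Cl-]
Why: The C3 alkoxide should displace the anti-periplanar C4 mesylate to the α-epoxide (inversion), and chloride should then open it at C4 by Fürst–Plattner trans-diaxial attack at the secondary carbon remote from the electron-withdrawing C2 ester (second inversion), giving the 3α-OH/4β-Cl chlorohydrin with net retention at C4.

Step 14
Reactants: 23 chlorohydrin
Product: 24 target CNP0158207.1
Conditions: 1,2:4,5-di-O-isopropylidene-β-D-erythro-2,3-hexodiulo-2,6-pyranose (1 equiv), Oxone (2KHSO5·KHSO4·K2SO4), NaHCO3 buffer (pH about 8), Bu4NHSO4 (cat.), MeCN–dimethoxymethane–H2O, 0 °C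
Reagents that add atoms: potassium peroxymonosulfate, [K+].[O-]S(=O)(=O)OO
Why: Shi epoxidation, in which the dioxirane of the D-fructose-derived ketone should attack the electron-rich trisubstituted C10=C11 alkene in preference to the 1,1-disubstituted and angelate alkenes and is expected to give the 10R epoxide by catalyst control; the buffer is kept near neutral so that the chlorohydrin does not close.

Compound list
1 | 2,2-dimethyl-1,3-dioxan-5-one | CC1(C)OCC(=O)CO1 | starting material
2 | N,N-dimethylhydrazine | CN(C)N | starting material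
3 | 2,2-dimethyl-1,3-dioxan-5-one N,N-dimethylhydrazone | CN(C)N=C1COC(C)(C)OC1 | intermediate
4 | 2,2,4-trimethyl-1,3-dioxan-5-one N,N-dimethylhydrazone (racemic) | CC1OC(C)(C)OCC1=NN(C)C | intermediate
5 | 2,2,4-trimethyl-1,3-dioxan-5-one (racemic) | CC1OC(C)(C)OCC1=O | intermediate
6 | trimethyl[(2,2,4-trimethyl-4H-1,3-dioxin-5-yl)oxy]silane (racemic) | CC1OC(C)(C)OC=C1O[Si](C)(C)C | intermediate
7 | 3-(trimethylsilyl)prop-2-ynal | C[Si](C)(C)C#CC=O | starting material
8 | (triphenylphosphoranylidene)acetaldehyde | O=CC=P(c1ccccc1)(c1ccccc1)c1ccccc1 | starting material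
9 | (E)-5-(trimethylsilyl)pent-2-en-4-ynal | C[Si](C)(C)C#C/C=C/C=O | intermediate
10 | (3R)-3-(2,2,6-trimethyl-5-oxo-1,3-dioxan-4-yl)-5-(trimethylsilyl)pent-4-ynal (epimers at the two dioxanone carbons) | O=CC[C@H](C#C[Si](C)(C)C)C1OC(C)(C)OC(C)C1=O | intermediate
11 | 8-hydroxy-1,3,3-trimethyl-6-[(trimethylsilyl)ethynyl]-2,4-dioxabicyclo[3.3.1]nonan-9-one (4β-OH, 6α-alkynyl) | C[Si](C)(C)C#C[C@H]1C[C@H](O)[C@@](C)(OC(C)(C)O2)C(=O)[C@H]12 | intermediate
12 | 1,3,3-trimethyl-6-[(trimethylsilyl)ethynyl]-2,4-dioxabicyclo[3.3.1]nonane-8,9-diol (2α-OH, 4β-OH) | C[Si](C)(C)C#C[C@H]1C[C@H](O)[C@@](C)(OC(C)(C)O2)[C@@H](O)[C@H]12 | intermediate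
13 | 6-ethynyl-1,3,3-trimethyl-2,4-dioxabicyclo[3.3.1]nonane-8,9-diol | C#C[C@H]1C[C@H](O)[C@@](C)(OC(C)(C)O2)[C@@H](O)[C@H]12 | intermediate
14 | 6-(1-iodoethenyl)-1,3,3-trimethyl-2,4-dioxabicyclo[3.3.1]nonane-8,9-diol | C=C(I)[C@H]1C[C@H](O)[C@@](C)(OC(C)(C)O2)[C@@H](O)[C@H]12 | intermediate
15 | 4-methylpent-3-en-1-ol | CC(C)=CCCO | starting material
16 | 4-methylpent-3-enal | CC(C)=CCC=O | intermediate
17 | 6-[(3S)-3-hydroxy-6-methylhepta-1,5-dien-2-yl]-1,3,3-trimethyl-2,4-dioxabicyclo[3.3.1]nonane-8,9-diol | C=C([C@H](CC=C(C)C)O)[C@H]1C[C@H](O)[C@@](C)(OC(C)(C)O2)[C@@H](O)[C@H]12 | intermediate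
18 | angelic acid, (Z)-2-methylbut-2-enoic acid | C/C=C(/C)C(=O)O | starting material
19 | C2,C8-bis-angelate of 17 (4β-OH free) | C=C([C@H](CC=C(C)C)OC(=O)/C(C)=C\C)[C@H]1C[C@H](O)[C@@](C)(OC(C)(C)O2)[C@@H](OC(=O)/C(C)=C\C)[C@H]12 | intermediate
20 | 4β-methanesulfonate of 19 | C=C([C@H](CC=C(C)C)OC(=O)/C(C)=C\C)[C@H]1C[C@H](OS(C)(=O)=O)[C@@](C)(OC(C)(C)O2)[C@@H](OC(=O)/C(C)=C\C)[C@H]12 | intermediate
21 | 1α,3α-diol 4β-mesylate 2α,C8-bis-angelate (acetonide removed) | C=C([C@H](CC=C(C)C)OC(=O)/C(C)=C\C)[C@H]1C[C@H](OS(C)(=O)=O)[C@@](C)(O)[C@@H](OC(=O)/C(C)=C\C)[C@H]1O | intermediate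
22 | 3α,4α-epoxide 1α-ol 2α,C8-bis-angelate | C=C([C@H](CC=C(C)C)OC(=O)/C(C)=C\C)[C@H]1C[C@H]2O[C@@]2(C)[C@@H](OC(=O)/C(C)=C\C)[C@H]1O | intermediate
23 | 10,11-alkene analogue of the target (3α-OH, 4β-Cl) | C=C([C@H](CC=C(C)C)OC(=O)/C(C)=C\C)[C@H]1C[C@H](Cl)[C@@](C)(O)[C@@H](OC(=O)/C(C)=C\C)[C@H]1O | intermediate
24 | CNP0158207.1 | C=C([C@H](C[C@H]1OC1(C)C)OC(=O)/C(C)=C\C)[C@H]1C[C@H](Cl)[C@@](C)(O)[C@@H](OC(=O)/C(C)=C\C)[C@H]1O | target

Total step count: 14. Longest linear sequence: 12 steps (steps 1, 2, 3, 5, 6, 7, 9, 10, 11, 12, 13, 14; from 1 to 24).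

Steps most likely to fail

Step 5. The oxygen-rich silyl enol ether may hydrolyse faster than it adds to the iminium ion, the facial selectivity at C6 may erode, or ring closure may stay incomplete because the strained acetonide bridge favours retro-aldol. Fallback, setting out from 5 and coming back at 11: ketone 5 is condensed with 2-(methoxymethyl)pyrrolidine over 4 Å sieves to the less substituted enamine F1 (the amine is used as the enantiomer that delivers 6R; the first run shows which face of C6 is attacked). Stork-type Michael addition of F1 to 9 and buffered aqueous hydrolysis give keto aldehyde 10, now isolated. A separate aldol closure with MgBr2·OEt2/Et3N in dry CH2Cl2 then gives 11.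

Step 10. Chemoselectivity between the C2 and C4 hydroxyls may be lost, or acylation at C2 may be too slow on the bicycle. Fallback, setting out from 11 and coming back at 20: the only hydroxyl of 11 is mesylated first (MsCl, Et3N) to keto mesylate F2, which cannot eliminate because C3 is quaternary and C1 a bridgehead. NaBH4 in MeOH at −40 °C is expected to attack C2 from the carbocycle face, since the acetonide methyl and the ring-oxygen lone pairs screen the other face, giving silyl hydroxy mesylate F3. K2CO3 in MeOH gives terminal alkyne F4, the conditions of steps 7 and 9 give vinyl iodide F5 and diol mesylate F6, and the acylation of step 10, now with only the two wanted hydroxyls, gives 20.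

Step 9. Facial selectivity at C8 may be poor with a branched alkenyl iodide and unprotected hydroxyls. Fallback, setting out from 17 as its C8 epimer mixture and coming back at 17: MnO2 in CH2Cl2 oxidises only the allylic C8 alcohol to enone F7, and Corey–Bakshi–Shibata reduction with the (R)-oxazaborolidine and catecholborane at −78 °C should return 17 as the 8S alcohol (alkenyl as the large group).

Further compounds
F1 | step 5 | 2-(methoxymethyl)-1-(2,2,4-trimethyl-4H-1,3-dioxin-5-yl)pyrrolidine (from one enantiomer of the amine, drawn without its configuration) | COCC1CCCN1C2=COC(C)(C)OC2C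
F2 | step 10 | 8-O-methanesulfonate of ketol 11 | C[Si](C)(C)C#C[C@H]1C[C@H](OS(C)(=O)=O)[C@@](C)(OC(C)(C)O2)C(=O)[C@H]12
F3 | step 10 | silyl hydroxy mesylate (2α-OH, 4β-OMs) | C[Si](C)(C)C#C[C@H]1C[C@H](OS(C)(=O)=O)[C@@](C)(OC(C)(C)O2)[C@@H](O)[C@H]12
F4 | step 10 | terminal alkyne hydroxy mesylate | C#C[C@H]1C[C@H](OS(C)(=O)=O)[C@@](C)(OC(C)(C)O2)[C@@H](O)[C@H]12
F5 | step 10 | vinyl iodide hydroxy mesylate | C=C(I)[C@H]1C[C@H](OS(C)(=O)=O)[C@@](C)(OC(C)(C)O2)[C@@H](O)[C@H]12
F6 | step 10 | C2,C8-diol 4β-mesylate | C=C([C@H](CC=C(C)C)O)[C@H]1C[C@H](OS(C)(=O)=O)[C@@](C)(OC(C)(C)O2)[C@@H](O)[C@H]12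
F7 | step 9 | C8 enone of 17 | C=C(C(=O)CC=C(C)C)[C@H]1C[C@H](O)[C@@](C)(OC(C)(C)O2)[C@@H](O)[C@H]12
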